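**Plan**

1. Numbering (used for all intermediates): C1 (=CHBr), C2 (CCl), C3/C4 (oxirane carbons, C3 quaternary), C5 (CH2), C6 (CHOH), C7 (CBr), C8 (CH2Cl).
2. Cuts: oxirane C4–O (back to a C3-OH/C4-Cl anti-chlorohydrin); C2–Cl and C1–Br (back to a terminal alkyne); C2–C3 (ethynyl Grignard + α-chloro methyl ketone); C3–CH3 (Weinreb amide); C4–Cl, C6–O and C7–Br (on a γ-lactone); C8–Cl and C6=C7 (Appel, Wittig).
3. Forward: the C3–C8 chain is made by Wittig olefination; a temporary γ-lactone (C3–C6, ring O on C6) is closed by catalytic asymmetric 5-exo bromolactonization and opened again once it has relayed C4; the C3 methyl and then C1–C2 are joined; the oxirane, the only ring of the target, is closed in the last but one step.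
4. Stereochemistry: C6 and C7 come from the one catalytic event (anti addition to the E-alkene); C4 by 1,3-induction on the lactone (trans-OH, inverted to cis-Cl); C3 by 1,2-induction from C4 (Cornforth); C4 is inverted again on oxirane closure; the Z-alkene comes from anti-hydrochlorination.
5. Enabling feature: the oxirane CH (C4) is bonded to the quaternary oxirane carbon C3, so C4 can carry chlorine in the precursor, where it steers attack on the C3 ketone and later leaves when the C3 oxygen (the former carbonyl O) closes the three-membered ring.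

Key step: step 11

Assumption: the bromolactonization catalyst is taken to give the (R,R)-lactone as drawn; if its sense of induction is the opposite, its enantiomer is used.

**Route**

Step 1
Reactants: 1 methyl 4-oxobutanoate; 2 2-(triphenylphosphoranylidene)propanal
Product: 3 methyl (4E)-5-methyl-6-oxohex-4-enoate
Conditions: PhMe, 90 °C
Reagents that add atoms: none
Why: Wittig olefination with a stabilised formyl ylide should give the (E)-2-methyl enal under thermodynamic control (chain trans to CHO), and the saturated aldehyde reacts much faster than the conjugated, α-branched product.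

Step 2
Reactants: 3 methyl (4E)-5-methyl-6-oxohex-4-enoate
Product: 4 methyl (4E)-6-hydroxy-5-methylhex-4-enoate
Conditions: NaBH4, CeCl3·7H2O (cat.), MeOH, 0 °C
Reagents that add atoms: none
Why: Luche-type 1,2-reduction should reduce the enal carbonyl chemoselectively and leave the methyl ester and the E-alkene untouched.

Step 3
Reactants: 4 methyl (4E)-6-hydroxy-5-methylhex-4-enoate
Product: 5 methyl (4E)-6-chloro-5-methylhex-4-enoate
Conditions: PPh3, CCl4, CH2Cl2, 0 °C to 40 °C
Reagents that add atoms: carbon tetrachloride, ClC(Cl)(Cl)Cl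
Why: Appel reaction; chloride displaces the alkoxyphosphonium group by SN2 at the primary allylic carbon, so the E geometry should be kept without allylic transposition.

Step 4
Reactants: 5 methyl (4E)-6-chloro-5-methylhex-4-enoate
Product: 6 (4E)-6-chloro-5-methylhex-4-enoic acid
Conditions: LiOH, THF/H2O, 0 °C; then 1 M HCl
Reagents that add atoms: lithium hydroxide (aqueous), [Li+].[OH-]
Why: Saponification; acyl substitution at the methyl ester by hydroxide is far faster at 0 °C than SN2 displacement of the allylic chloride, so the acid should form with the chloride intact.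

Step 5
Reactants: 6 (4E)-6-chloro-5-methylhex-4-enoic acid
Product: 7 (5R)-5-[(2R)-2-bromo-1-chloropropan-2-yl]oxolan-2-one
Conditions: TBCO (2,4,4,6-tetrabromocyclohexa-2,5-dienone), chiral BINOL-derived amidine–phenol bifunctional catalyst (10 mol %), PhMe/CH2Cl2, −50 °C
Reagents that add atoms: 2,4,4,6-tetrabromocyclohexa-2,5-dien-1-one, O=C1C(Br)=CC(Br)(Br)C=C1Br
Why: Catalytic enantioselective bromolactonization; the catalyst delivers Br+ to one face of the E-alkene and the bound carboxylate opens the bromonium ion anti in a 5-exo mode at C6 (favoured by ring size and by the inductively deactivating CH2Cl on C7), which sets C6 (R) and C7 (R) in one event and ties C6–O into a temporary ring.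

Step 6
Reactants: 7 (5R)-5-[(2R)-2-bromo-1-chloropropan-2-yl]oxolan-2-one
Product: 9 (3S,5R)-5-[(2R)-2-bromo-1-chloropropan-2-yl]-3-hydroxyoxolan-2-one, via potassium lactone enolate 8 (not isolated)
Conditions: KHMDS, THF, −78 °C; then 2-(phenylsulfonyl)-3-phenyloxaziridine, −78 °C; sat. NH4Cl
Reagents that add atoms: 2-(phenylsulfonyl)-3-phenyloxaziridine (Davis oxaziridine), O=S(=O)(c1ccccc1)N1OC1c1ccccc1
Why: Enolate hydroxylation with the Davis oxaziridine; the planar enolate should be attacked on the face opposite the bulky C7 substituent on C6, giving the trans hydroxy lactone (1,3-induction across the ring).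

Step 7
Reactants: 9 (3S,5R)-5-[(2R)-2-bromo-1-chloropropan-2-yl]-3-hydroxyoxolan-2-one
Product: 10 (3R,5R)-5-[(2R)-2-bromo-1-chloropropan-2-yl]-3-chlorooxolan-2-one
Conditions: PPh3, CCl4, MeCN, rt
Reagents that add atoms: carbon tetrachloride, ClC(Cl)(Cl)Cl
Why: Appel reaction at an α-hydroxy ester; SN2 displacement of the oxyphosphonium group with inversion turns the trans alcohol into the cis chloride, which is the C4 configuration needed for the later invertive oxirane closure.

Step 8
Reactants: 10 (3R,5R)-5-[(2R)-2-bromo-1-chloropropan-2-yl]-3-chlorooxolan-2-one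
Product: 11 (2R,4R,5R)-5-bromo-2,6-dichloro-4-hydroxy-N-methoxy-N,5-dimethylhexanamide
Conditions: MeNH(OMe)·HCl, AlMe3, CH2Cl2, 0 °C to rt; aq. Rochelle salt
Reagents that add atoms: N,O-dimethylhydroxylamine hydrochloride, CNOC.Cl
Why: Weinreb aminolysis of the lactone with the aluminium amide made in situ opens the temporary ring; the weakly basic aluminium reagent should not epimerise the α-chloro centre, and the aluminium-bound C6 oxygen is too weakly nucleophilic to displace the neighbouring tertiary bromide.

Step 9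
Reactants: 11 (2R,4R,5R)-5-bromo-2,6-dichloro-4-hydroxy-N-methoxy-N,5-dimethylhexanamide
Product: 12 (2R,4R,5R)-5-bromo-4-[tert-butyl(dimethyl)silyl]oxy-2,6-dichloro-N-methoxy-N,5-dimethylhexanamide
Conditions: TBSOTf, 2,6-lutidine, CH2Cl2, −78 °C to 0 °C
Reagents that add atoms: tert-butyldimethylsilyl trifluoromethanesulfonate, CC(C)(C)[Si](C)(C)OS(=O)(=O)C(F)(F)F
Why: Silylation of the hindered secondary alcohol with a silyl triflate protects the C6 hydroxyl of the bromohydrin, which would otherwise relactonise onto the amide or close onto C7 under the basic steps ahead.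

Step 10
Reactants: 12 (2R,4R,5R)-5-bromo-4-[tert-butyl(dimethyl)silyl]oxy-2,6-dichloro-N-methoxy-N,5-dimethylhexanamide
Product: 13 (3R,5R,6R)-6-bromo-5-[tert-butyl(dimethyl)silyl]oxy-3,7-dichloro-6-methylheptan-2-one
Conditions: MeMgBr, THF, −78 °C to 0 °C; sat. NH4Cl
Reagents that add atoms: methylmagnesium bromide, C[Mg]Br
Why: Weinreb ketone synthesis; the N-methoxy-N-methyl amide takes up only one equivalent of the Grignard reagent and releases the α-chloro methyl ketone on work-up, and the low temperature limits enolisation at C4.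

Step 11
Reactants: 13 (3R,5R,6R)-6-bromo-5-[tert-butyl(dimethyl)silyl]oxy-3,7-dichloro-6-methylheptan-2-one; 14 ethynylmagnesium bromide
Product: 16 (3S,4R,6R,7R)-7-bromo-6-[tert-butyl(dimethyl)silyl]oxy-4,8-dichloro-3,7-dimethyloct-1-yn-3-ol, via bromomagnesium alkoxide 15 (not isolated)
Conditions: THF, −78 °C to −40 °C; sat. NH4Cl at −78 °C
Reagents that add atoms: none
Why: The acetylide carbon of 14 adds to the C3 carbonyl of 13 through a Cornforth (anti-dipolar C4–Cl/C3=O) or, equivalently, polar Felkin–Anh transition state, passing the C4 hydrogen and not the C5 methylene. The closest known reaction type is the Cornforth-type addition of Grignard reagents to α-chloro ketones, the chlorohydrin route to trisubstituted oxiranes. No ring is closed here: the magnesium alkoxide 15 should not displace chloride below −40 °C and is protonated cold, so the 3-exo-tet oxirane closure is kept for step 14, after the alkyne has been processed under acidic conditions. The new quaternary stereocentre C3 (S in 16, R in the target after the CIP priority change) is controlled by the chlorine-bearing stereocentre C4 (1,2-induction), which should give the anti-chlorohydrin. The step needs addition to outrun enolisation of the α-chloro ketone and must spare the tertiary bromide and the primary chloride; the weakly basic sp-Grignard reagent, the low temperature and the neopentyl-type, β-heteroatom-deactivated halides should secure this. The chlorine on C4 thus serves as control element, as latent leaving group and, through its inversion, as the source of the C4 configuration.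

Step 12
Reactants: 16 (3S,4R,6R,7R)-7-bromo-6-[tert-butyl(dimethyl)silyl]oxy-4,8-dichloro-3,7-dimethyloct-1-yn-3-ol
Product: 17 (3S,4R,6R,7R)-1,7-dibromo-6-[tert-butyl(dimethyl)silyl]oxy-4,8-dichloro-3,7-dimethyloct-1-yn-3-ol
Conditions: NBS, AgNO3 (10 mol %), acetone, rt, dark
Reagents that add atoms: N-bromosuccinimide, O=C1CCC(=O)N1Br
Why: Silver-catalysed electrophilic bromination of a terminal alkyne gives the 1-bromoalkyne under neutral conditions; the tertiary bromide is deactivated towards silver-assisted ionisation by its β-chloro and β-silyloxy substituents, and the free tertiary alcohol and the secondary chloride are inert.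

Step 13
Reactants: 17 (3S,4R,6R,7R)-1,7-dibromo-6-[tert-butyl(dimethyl)silyl]oxy-4,8-dichloro-3,7-dimethyloct-1-yn-3-ol
Product: 18 (1Z,3R,4R,6R,7R)-1,7-dibromo-6-[tert-butyl(dimethyl)silyl]oxy-2,4,8-trichloro-3,7-dimethyloct-1-en-3-ol
Conditions: Pd(OAc)2 (5 mol %), LiCl, AcOH, rt
Reagents that add atoms: lithium chloride, [Li+].[Cl-]
Why: Palladium-catalysed anti-hydrochlorination of a 1-bromoalkyne; chloride attacks the Pd(II)-bound alkyne at C2 (distal to Br) anti to palladium and the vinyl–Pd bond is protonated by AcOH with retention, so Cl and Br end up cis (Z), and the oxirane is deliberately not yet present because LiCl/AcOH would open it.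

Step 14
Reactants: 18 (1Z,3R,4R,6R,7R)-1,7-dibromo-6-[tert-butyl(dimethyl)silyl]oxy-2,4,8-trichloro-3,7-dimethyloct-1-en-3-ol
Product: 19 tert-butyl{[(2R,3R)-3-bromo-1-[(2S,3R)-3-[(Z)-2-bromo-1-chloroethenyl]-3-methyloxiran-2-yl]-4-chloro-3-methylbutan-2-yl]oxy}dimethylsilane
Conditions: K2CO3, MeOH, 0 °C to rt
Reagents that add atoms: none
Why: Base-mediated halohydrin cyclisation; the tertiary alkoxide displaces the antiperiplanar C4 chloride (3-exo-tet, SN2) with inversion at C4, which should give the oxirane with the haloalkenyl group trans to the C5 chain, while the silylated C6 oxygen cannot close onto C7.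

Step 15
Reactants: 19 tert-butyl{[(2R,3R)-3-bromo-1-[(2S,3R)-3-[(Z)-2-bromo-1-chloroethenyl]-3-methyloxiran-2-yl]-4-chloro-3-methylbutan-2-yl]oxy}dimethylsilane
Product: 20 (2R,3R)-3-bromo-1-[(2S,3R)-3-[(Z)-2-bromo-1-chloroethenyl]-3-methyloxiran-2-yl]-4-chloro-3-methylbutan-2-ol
Conditions: HF·pyridine, pyridine, THF, 0 °C to rt
Reagents that add atoms: none
Why: Fluoride-mediated desilylation under buffered, non-basic conditions frees the C6 hydroxyl without forming an alkoxide, so the tertiary bromide should not be displaced and the oxirane should survive.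

**Compound list**

1 | methyl 4-oxobutanoate | COC(=O)CCC=O | starting material
2 | 2-(triphenylphosphoranylidene)propanal | CC(C=O)=P(c1ccccc1)(c1ccccc1)c1ccccc1 | starting material
3 | methyl (4E)-5-methyl-6-oxohex-4-enoate | COC(=O)CC/C=C(\C)C=O | intermediate
4 | methyl (4E)-6-hydroxy-5-methylhex-4-enoate | COC(=O)CC/C=C(\C)CO | intermediate
5 | methyl (4E)-6-chloro-5-methylhex-4-enoate | COC(=O)CC/C=C(\C)CCl | intermediate
6 | (4E)-6-chloro-5-methylhex-4-enoic acid | OC(=O)CC/C=C(\C)CCl | intermediate
7 | (5R)-5-[(2R)-2-bromo-1-chloropropan-2-yl]oxolan-2-one | C[C@](Br)(CCl)[C@@H]1OC(=O)CC1 | intermediate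
8 | potassium enolate of 7 (not isolated) | C[C@](Br)(CCl)[C@@H]1OC([O-])=CC1.[K+] | intermediate
9 | (3S,5R)-5-[(2R)-2-bromo-1-chloropropan-2-yl]-3-hydroxyoxolan-2-one (OH trans to the side chain) | C[C@](Br)(CCl)[C@@H]1OC(=O)[C@@H](O)C1 | intermediate
10 | (3R,5R)-5-[(2R)-2-bromo-1-chloropropan-2-yl]-3-chlorooxolan-2-one (Cl cis to the side chain) | C[C@](Br)(CCl)[C@@H]1OC(=O)[C@H](Cl)C1 | intermediate
11 | (2R,4R,5R)-5-bromo-2,6-dichloro-4-hydroxy-N-methoxy-N,5-dimethylhexanamide | CON(C)C(=O)[C@H](Cl)C[C@@H](O)[C@@](C)(Br)CCl | intermediate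
12 | (2R,4R,5R)-5-bromo-4-[tert-butyl(dimethyl)silyl]oxy-2,6-dichloro-N-methoxy-N,5-dimethylhexanamide | CON(C)C(=O)[C@H](Cl)C[C@@H](O[Si](C)(C)C(C)(C)C)[C@@](C)(Br)CCl | intermediate
13 | (3R,5R,6R)-6-bromo-5-[tert-butyl(dimethyl)silyl]oxy-3,7-dichloro-6-methylheptan-2-one | CC(=O)[C@H](Cl)C[C@@H](O[Si](C)(C)C(C)(C)C)[C@@](C)(Br)CCl | intermediate
14 | ethynylmagnesium bromide | C#C[Mg]Br | starting material
15 | bromomagnesium alkoxide of 16 (not isolated) | C#C[C@](C)(O[Mg]Br)[C@H](Cl)C[C@@H](O[Si](C)(C)C(C)(C)C)[C@@](C)(Br)CCl | intermediate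
16 | (3S,4R,6R,7R)-7-bromo-6-[tert-butyl(dimethyl)silyl]oxy-4,8-dichloro-3,7-dimethyloct-1-yn-3-ol | C#C[C@](C)(O)[C@H](Cl)C[C@@H](O[Si](C)(C)C(C)(C)C)[C@@](C)(Br)CCl | intermediate
17 | (3S,4R,6R,7R)-1,7-dibromo-6-[tert-butyl(dimethyl)silyl]oxy-4,8-dichloro-3,7-dimethyloct-1-yn-3-ol | BrC#C[C@](C)(O)[C@H](Cl)C[C@@H](O[Si](C)(C)C(C)(C)C)[C@@](C)(Br)CCl | intermediate
18 | (1Z,3R,4R,6R,7R)-1,7-dibromo-6-[tert-butyl(dimethyl)silyl]oxy-2,4,8-trichloro-3,7-dimethyloct-1-en-3-ol | Br/C=C(\Cl)[C@](C)(O)[C@H](Cl)C[C@@H](O[Si](C)(C)C(C)(C)C)[C@@](C)(Br)CCl | intermediate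
19 | tert-butyl{[(2R,3R)-3-bromo-1-[(2S,3R)-3-[(Z)-2-bromo-1-chloroethenyl]-3-methyloxiran-2-yl]-4-chloro-3-methylbutan-2-yl]oxy}dimethylsilane | C[C@](Br)(CCl)[C@H](O[Si](C)(C)C(C)(C)C)C[C@@H]1O[C@@]1(C)/C(Cl)=C/Br | intermediate
20 | (2R,3R)-3-bromo-1-[(2S,3R)-3-[(Z)-2-bromo-1-chloroethenyl]-3-methyloxiran-2-yl]-4-chloro-3-methylbutan-2-ol | C[C@](Br)(CCl)[C@H](O)C[C@@H]1O[C@@]1(C)/C(Cl)=C/Br | target

**Step count and risks**

Total steps: 15. Longest linear sequence: 15 steps (1 to 20).

Steps most likely to fail: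

1. Step 5. The catalyst may discriminate the faces of the E-trisubstituted alkene poorly, or some 6-endo closure at C7 may compete. Fallback, setting out from 6: uncatalysed bromolactonization (NBS, NaHCO3, CH2Cl2) should give the racemic anti-bromolactone, that is 7 together with its enantiomer (5S)-5-[(2S)-2-bromo-1-chloropropan-2-yl]oxolan-2-one F1. Aminolysis of the racemate with (S)-1-phenylethylamine and AlMe3 would give two diastereomeric γ-hydroxy amides, (4R,5R)-5-bromo-6-chloro-4-hydroxy-5-methyl-N-[(1S)-1-phenylethyl]hexanamide F2 and (4S,5S)-5-bromo-6-chloro-4-hydroxy-5-methyl-N-[(1S)-1-phenylethyl]hexanamide F3, to be separated by chromatography or crystallisation. Acid-catalysed relactonisation of F2 (p-TsOH, PhMe, 80 °C; N-to-O acyl transfer) comes back to the route at 7.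

2. Step 11. Enolisation of the α-chloro ketone (with loss of the C4 configuration) may compete with addition, and the small sp-nucleophile may show incomplete facial selectivity. Fallback, setting out from 13: the less basic and bulkier organocerium reagent from lithium (trimethylsilyl)acetylide and anhydrous CeCl3 (THF, −78 °C) should add in the same Cornforth sense and give (3S,4R,6R,7R)-7-bromo-6-[tert-butyl(dimethyl)silyl]oxy-4,8-dichloro-3,7-dimethyl-1-(trimethylsilyl)oct-1-yn-3-ol F4. Direct bromodesilylation of F4 (NBS, cat. AgNO3, acetone) comes back to the route at 17, without passing through 16.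

3. Step 13. Chloropalladation at the hindered C2 may be slow, so that loss of regiocontrol or ionisation of the tertiary propargylic alcohol under Pd(II)/AcOH competes. Fallback, setting out from 16: [hydroxy(tosyloxy)iodo]benzene (Koser's reagent, CH2Cl2, rt) should give the alkynyl(phenyl)iodonium salt [(3S,4R,6R,7R)-7-bromo-6-[tert-butyl(dimethyl)silyl]oxy-4,8-dichloro-3-hydroxy-3,7-dimethyloct-1-yn-1-yl](phenyl)iodonium tosylate F5. Michael-type anti addition of HCl (LiCl, AcOH, rt), in which the iodonium group fixes chloride attack at C2, would give [(1Z,3R,4R,6R,7R)-7-bromo-6-[tert-butyl(dimethyl)silyl]oxy-2,4,8-trichloro-3-hydroxy-3,7-dimethyloct-1-en-1-yl](phenyl)iodonium tosylate F6. Copper-mediated replacement of the iodonium group by bromide with retention (CuBr, KBr, DMF, rt) comes back to the route at 18.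

Further compounds

F1 | step 5 | (5S)-5-[(2S)-2-bromo-1-chloropropan-2-yl]oxolan-2-one | C[C@@](Br)(CCl)[C@H]1OC(=O)CC1
F2 | step 5 | (4R,5R)-5-bromo-6-chloro-4-hydroxy-5-methyl-N-[(1S)-1-phenylethyl]hexanamide | C[C@H](NC(=O)CC[C@@H](O)[C@@](C)(Br)CCl)c1ccccc1
F3 | step 5 | (4S,5S)-5-bromo-6-chloro-4-hydroxy-5-methyl-N-[(1S)-1-phenylethyl]hexanamide | C[C@H](NC(=O)CC[C@H](O)[C@](C)(Br)CCl)c1ccccc1
F4 | step 11 | (3S,4R,6R,7R)-7-bromo-6-[tert-butyl(dimethyl)silyl]oxy-4,8-dichloro-3,7-dimethyl-1-(trimethylsilyl)oct-1-yn-3-ol | C[Si](C)(C)C#C[C@](C)(O)[C@H](Cl)C[C@@H](O[Si](C)(C)C(C)(C)C)[C@@](C)(Br)CCl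
F5 | step 13 | [(3S,4R,6R,7R)-7-bromo-6-[tert-butyl(dimethyl)silyl]oxy-4,8-dichloro-3-hydroxy-3,7-dimethyloct-1-yn-1-yl](phenyl)iodonium 4-methylbenzenesulfonate | c1ccccc1[I+]C#C[C@](C)(O)[C@H](Cl)C[C@@H](O[Si](C)(C)C(C)(C)C)[C@@](C)(Br)CCl.Cc1ccc(cc1)S(=O)(=O)[O-]
F6 | step 13 | [(1Z,3R,4R,6R,7R)-7-bromo-6-[tert-butyl(dimethyl)silyl]oxy-2,4,8-trichloro-3-hydroxy-3,7-dimethyloct-1-en-1-yl](phenyl)iodonium 4-methylbenzenesulfonate | c1ccccc1[I+]/C=C(\Cl)[C@](C)(O)[C@H](Cl)C[C@@H](O[Si](C)(C)C(C)(C)C)[C@@](C)(Br)CCl.Cc1ccc(cc1)S(=O)(=O)[O-]
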